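The strategy reads the tertiary C1–OH of the cycloheptane (ring A: C1, C5–C10) as the remnant of an oxygen bridge to the C8 methylene. C8 lies 1,4 to C1 across the C9(OH)–C10(CH3) pair. Ring A then becomes an 8-oxabicyclo[3.2.1]octane, the adduct of a six-membered carbonyl ylide (C8–O–C1) and an (E)-propenyl silyl ether. One Rh2(OAc)4-catalysed cascade converts an open-chain, D-tartrate-derived diazo diketo ester into the ylide and then the cycloadduct. It forges C8–C9 and C10–C1, ring A and four stereocentres. SmI2 later cuts C8–O, the C7 ketone becomes lactone ring B, and the slim C1 alkynyl group serves as a masked β-hydroxy ketone.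

Key step: step 7

Remark (numbering used throughout): C1 = C(OH) bearing the side chain C2(=O)–C3H2–C4H(OH)–C15H3; C5 = CH–O-acyl; C6 = CH–O of the lactone; C7 = ring-fusion CH; C8 = CH2; C9 = CHOH; C10 = CH(C14H3); C11–C13 = methylene lactone carbons. The target is 1S,4R,5S,6R,7S,9R,10S,2'S. TBS = tert-butyldimethylsilyl.

Step 1
Reactants: 1 (R)-but-3-yn-2-ol
Product: 2 (R)-3-(tert-butyldimethylsilyloxy)but-1-yne
Conditions: TBSCl, imidazole, CH2Cl2, 0 °C to rt
Reagents that add atoms: tert-butyldimethylsilyl chloride, CC(C)(C)[Si](C)(C)Cl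
Why: Routine imidazole-promoted silyl ether formation masks the C4 hydroxyl, whose R configuration is bought in with 1 and is never touched again.

Step 2
Reactants: 3 allyl tert-butyldimethylsilyl ether
Product: 4 (E)-1-(tert-butyldimethylsilyloxy)prop-1-ene
Conditions: [Ir(cod)(PMePh2)2]PF6 (1 mol %, activated with H2), THF, rt
Reagents that add atoms: none
Why: Cationic iridium hydride catalysed allyl-to-propenyl ether isomerisation (1,3-hydrogen shift through a π-allyl hydride) is the standard kinetic entry to E-configured enol ethers, the geometry that later fixes the trans relation of C9–O and C10–CH3.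

Step 3
Reactants: 5 dimethyl (4S,5S)-2,2-dimethyl-1,3-dioxolane-4,5-dicarboxylate
Product: 6 (4S,5S)-N,N'-dimethoxy-N,N',2,2-tetramethyl-1,3-dioxolane-4,5-dicarboxamide
Conditions: MeNH(OMe)·HCl, i-PrMgCl, THF, −20 °C
Reagents that add atoms: N,O-dimethylhydroxylamine hydrochloride, CNOC.Cl
Why: Aminolysis of both esters by the chloromagnesium amide (Weinreb amide synthesis) keeps the C2-symmetric trans-dioxolane, so C5 and C6 come from the chiral pool.

Step 4
Reactants: 6 bis(Weinreb amide); 7 tert-butyl acetate
Product: 8 tert-butyl 3-[(4S,5S)-5-(N-methoxy-N-methylcarbamoyl)-2,2-dimethyl-1,3-dioxolan-4-yl]-3-oxopropanoate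
Conditions: LiN(i-Pr)2 (1.1 equiv), 7 (1.1 equiv), THF, −78 °C; then 6, −78 °C; AcOH quench at −78 °C
Reagents that add atoms: none
Why: Crossed Claisen-type acylation of the lithium enolate of 7 should stop at monoaddition because the chelated tetrahedral adduct survives until the cold quench and shields the neighbouring amide, and either amide of C2-symmetric 6 gives the same product.

Step 5
Reactants: 8 β-keto ester Weinreb amide; 2 silyloxy alkyne
Product: 9 tert-butyl 3-{(4S,5S)-5-[(4R)-4-(tert-butyldimethylsilyloxy)pent-2-ynoyl]-2,2-dimethyl-1,3-dioxolan-4-yl}-3-oxopropanoate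
Conditions: 2 (2.3 equiv), n-BuLi (2.2 equiv), THF, −78 °C; then 8, −78 to −20 °C; inverse quench into cold 0.5 M HCl
Reagents that add atoms: none
Why: The first equivalent of lithium acetylide only deprotonates the β-keto ester, which is thereby self-protected as its enolate, and the second adds to the Weinreb amide (ketone synthesis through the stable chelate), while the acidic inverse quench keeps the liberated amine from adding to the ynone.

Step 6
Reactants: 9 ynone β-keto ester
Product: 10 tert-butyl 2-diazo-3-{(4S,5S)-5-[(4R)-4-(tert-butyldimethylsilyloxy)pent-2-ynoyl]-2,2-dimethyl-1,3-dioxolan-4-yl}-3-oxopropanoate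
Conditions: 4-acetamidobenzenesulfonyl azide, Et3N, MeCN, 0 °C to rt
Reagents that add atoms: 4-acetamidobenzenesulfonyl azide, CC(=O)Nc1ccc(cc1)S(=O)(=O)N=[N+]=[N-]
Why: Regitz diazo transfer to the activated C8 methylene is mild enough for the ynone, and aldol closure of C8 onto C1 is disfavoured because it would give a trans-fused bicyclo[3.3.0] system.

Step 7
Reactants: 10 diazo diketo ester; 4 (E)-propenyl silyl ether
Product: 12 oxa-bridged cycloadduct (8-oxabicyclo[3.2.1]octan-2-one core; C9-OTBS endo; C10-CH3 exo; O5/O6 acetonide diequatorial), via carbonyl ylide 11 (not isolated)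
Conditions: Rh2(OAc)4 (2 mol %), 4 (5 equiv), PhCF3, 40 °C, slow addition of 10
Reagents that add atoms: none
Why: Rh2(OAc)4 expels N2 from 10, a lone pair of the C1 ketone oxygen captures the electrophilic carbenoid carbon C8 (closure of a six-membered ring trans-fused to the dioxolane) to give ylide 11, and 11 adds suprafacially as a 4π dipole across 4, which is the known tandem carbonyl ylide formation–1,3-dipolar cycloaddition of 2-diazo-3,6-diketo esters with electron-rich alkenes (inverse electron demand). The cycloaddition closes the oxolane O–C8–C9–C10–C1 in a concerted [3+2] mode and thereby the seven-membered carbocycle C1–C5–C6–C7–C8–C9–C10 (formal [5+2]). Regiochemistry: C1 is the oxocarbenium-like terminus (largest LUMO coefficient, lowered further by the alkynyl group) and pairs with the nucleophilic methyl-bearing carbon of 4, while the malonate-like C8 pairs with the oxygen-bearing carbon. Facial control at C1 and C8: the trans-fused acetonide locks O5 and O6 pseudo-equatorial, so only attack anti to the axial C5–H leads directly to a chair oxane, whereas the other face would give a twist-boat. C9 and C10: the E geometry of 4 is transferred stereospecifically (OTBS and CH3 trans), and the single endo position should be taken by the small oxygen above the flat C7 carbonyl while CH3 goes exo, away from O5 and the axial C6–H. Chemoselectivity requires ylide formation to outrun cyclopropanation of 4 and self-trapping by the ynone, which the intramolecular six-ring capture, the slow addition of 10 and the excess of 4 secure.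

Step 8
Reactants: 12 cycloadduct
Product: 13 ring-opened cycloheptanone β-keto ester with free C1–OH (C8 epimers and enol)
Conditions: SmI2 (2.5 equiv), THF–MeOH (20:1), −78 °C
Reagents that add atoms: none
Why: Two-electron reduction of an α-alkoxy ketone by SmI2 expels the bridging oxygen from C8, because the strained C8–O bond overlaps with the C7 ketyl π system and gives a stabilised trivalent samarium β-keto ester enolate, whereas the equatorial C6–O bond lies near the carbonyl plane and stays, and C1 keeps its oxygen and configuration.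

Step 9
Reactants: 13 β-keto ester acetonide
Product: 15 cycloheptanone triol (C1–OH C5–OH C6–OH free; C4 and C9 still OTBS), via beta-keto acid 14 (not isolated)
Conditions: 85% aq H3PO4, toluene, rt to 40 °C
Reagents that add atoms: none
Why: Aqueous phosphoric acid is a mild reagent for tert-butyl ester cleavage that tolerates TBS ethers, it should also hydrolyse the strained trans-fused acetonide, and β-keto acid 14 loses CO2 on gentle warming, which erases the stereorandom C8 centre.

Step 10
Reactants: 15 cycloheptanone triol; 16 (triphenylphosphoranylidene)ketene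
Product: 18 butenolide diol (C7=C11), via ester phosphorane 17 (not isolated)
Conditions: 16 (1.1 equiv), toluene, 80 °C
Reagents that add atoms: none
Why: The most acidic and least hindered hydroxyl (the C6 α-ketol OH, since C5–OH is neopentylic and C1–OH tertiary) adds to the cumulated ylide to give 17, whose intramolecular Wittig reaction with the C7 ketone closes the five-membered ring (Bestmann butenolide synthesis).

Step 11
Reactants: 18 butenolide diol
Product: 19 cis-fused saturated γ-lactone diol (7S)
Conditions: Li[HB(s-Bu)3] (L-Selectride, 4 equiv), THF, −78 to −40 °C; AcOH quench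
Reagents that add atoms: none
Why: Conjugate (1,4-) hydride addition by the bulky borohydride, which is inert to the internal alkyne, should deliver hydride to C7 from the convex face that carries H6 (the other face is covered by the C5–C1–C10–C9 loop of ring A), which sets 7S and the cis ring fusion.

Step 12
Reactants: 19 saturated lactone diol
Product: 22 alpha-methylene lactone diol, via Mannich base 20 (not isolated), via ammonium iodide 21 (not isolated)
Conditions: LiN(i-Pr)2 (4 equiv), THF, −78 °C; CH2=NMe2+ I−, −78 °C to rt; crude, MeI, THF, rt; aq NaHCO3, CH2Cl2, rt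
Reagents that add atoms: N,N-dimethylmethyleneiminium iodide (Eschenmoser's salt), C=[N+](C)C.[I-]; iodomethane, CI
Why: In this classical α-methylenation of a γ-lactone the trianion (two alkoxides plus the C11 enolate) undergoes a Mannich reaction, and exhaustive methylation followed by mild-base Hofmann-type β-elimination gives the exocyclic C11=C13 bond without touching C7.

Step 13
Reactants: 22 α-methylene lactone diol; 23 (S)-2-methylbutanoic anhydride
Product: 24 C5 (S)-2-methylbutanoate, bis-TBS ether
Conditions: 23 (2 equiv), DMAP, Et3N, CH2Cl2, rt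
Reagents that add atoms: none
Why: DMAP-catalysed acyl transfer esterifies the only secondary hydroxyl, C5–OH, while the tertiary propargylic C1–OH stays free, and the preformed enantiopure anhydride avoids ketene formation and so keeps the 2'S centre.

Step 14
Reactants: 24 bis-TBS ester
Product: 25 alkynetriol (C1–OH, C4–OH, C9–OH free)
Conditions: HF·pyridine, pyridine, THF, 0 °C to rt
Reagents that add atoms: none
Why: Fluoride-mediated desilylation under buffered, weakly acidic conditions removes both TBS groups without conjugate addition to the methylene lactone or acyl migration.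

Step 15
Reactants: 25 alkynetriol
Product: 27 target CNP0291806.4, via cyclic enol ether 26 (not isolated)
Conditions: Ph3PAuNTf2 (5 mol %), THF–H2O (10:1), rt
Reagents that add atoms: water, O
Why: π-Activation of the alkyne by monovalent gold triggers 5-exo-dig hydroalkoxylation by the C9 hydroxyl, which is cis-1,3 to the alkynyl group, so oxygen is delivered to C2 only (the C5 ester carbonyl can reach the same carbon in a 6-exo mode), and hydrolysis of 26 in the flask releases the C2 ketone and C9–OH with C4 untouched.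

Compound list
1 | (R)-but-3-yn-2-ol | C#C[C@@H](C)O | starting material
2 | (R)-3-(tert-butyldimethylsilyloxy)but-1-yne | C#C[C@@H](C)O[Si](C)(C)C(C)(C)C | intermediate
3 | allyl tert-butyldimethylsilyl ether | C=CCO[Si](C)(C)C(C)(C)C | starting material
4 | (E)-1-(tert-butyldimethylsilyloxy)prop-1-ene | C/C=C/O[Si](C)(C)C(C)(C)C | intermediate
5 | dimethyl (4S,5S)-2,2-dimethyl-1,3-dioxolane-4,5-dicarboxylate (dimethyl 2,3-O-isopropylidene-D-tartrate) | CC1(C)O[C@H](C(=O)OC)[C@H](O1)C(=O)OC | starting material
6 | (4S,5S)-N,N'-dimethoxy-N,N',2,2-tetramethyl-1,3-dioxolane-4,5-dicarboxamide | CC1(C)O[C@H](C(=O)N(C)OC)[C@H](O1)C(=O)N(C)OC | intermediate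
7 | tert-butyl acetate | CC(=O)OC(C)(C)C | starting material
8 | tert-butyl 3-[(4S,5S)-5-(N-methoxy-N-methylcarbamoyl)-2,2-dimethyl-1,3-dioxolan-4-yl]-3-oxopropanoate | CC1(C)O[C@H](C(=O)CC(=O)OC(C)(C)C)[C@H](O1)C(=O)N(C)OC | intermediate
9 | tert-butyl 3-{(4S,5S)-5-[(4R)-4-(TBSO)pent-2-ynoyl]-2,2-dimethyl-1,3-dioxolan-4-yl}-3-oxopropanoate | CC1(C)O[C@H](C(=O)CC(=O)OC(C)(C)C)[C@H](O1)C(=O)C#C[C@@H](C)O[Si](C)(C)C(C)(C)C | intermediate
10 | 2-diazo derivative of 9 (open-chain diazo diketo ester) | CC1(C)O[C@H](C(=O)C(=[N+]=[N-])C(=O)OC(C)(C)C)[C@H](O1)C(=O)C#C[C@@H](C)O[Si](C)(C)C(C)(C)C | intermediate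
11 | six-membered carbonyl ylide C8(−)–O(+)=C1, trans-fused to the acetonide | CC3(C)O[C@@H]2C(=O)[C-](C(=O)OC(C)(C)C)[O+]=C(C#C[C@@H](C)O[Si](C)(C)C(C)(C)C)[C@H]2O3 | intermediate
12 | cycloadduct: 8-oxabicyclo[3.2.1]octan-2-one with C8–CO2t-Bu, C9–OTBS endo, C10–CH3 exo, C1 alkynyl, O5/O6 acetonide | CC3(C)O[C@@H]2C(=O)[C@@]4(C(=O)OC(C)(C)C)[C@@H](O[Si](C)(C)C(C)(C)C)[C@H](C)[C@@](O4)(C#C[C@@H](C)O[Si](C)(C)C(C)(C)C)[C@H]2O3 | intermediate
13 | cycloheptanone β-keto tert-butyl ester, C1–OH free, acetonide on O5/O6 (C8 unassigned) | CC3(C)O[C@@H]2C(=O)C(C(=O)OC(C)(C)C)[C@@H](O[Si](C)(C)C(C)(C)C)[C@H](C)[C@@](O)(C#C[C@@H](C)O[Si](C)(C)C(C)(C)C)[C@H]2O3 | intermediate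
14 | β-keto acid triol | O[C@@H]1C(=O)C(C(=O)O)[C@@H](O[Si](C)(C)C(C)(C)C)[C@H](C)[C@@](O)(C#C[C@@H](C)O[Si](C)(C)C(C)(C)C)[C@H]1O | intermediate
15 | cycloheptanone triol (C7 ketone, C8H2) | O[C@@H]1C(=O)C[C@@H](O[Si](C)(C)C(C)(C)C)[C@H](C)[C@@](O)(C#C[C@@H](C)O[Si](C)(C)C(C)(C)C)[C@H]1O | intermediate
16 | (triphenylphosphoranylidene)ketene (Bestmann ylide) | O=C=C=P(c1ccccc1)(c1ccccc1)c1ccccc1 | starting material
17 | C6–O (triphenylphosphoranylidene)acetate of 15 | O=C(C=P(c1ccccc1)(c1ccccc1)c1ccccc1)O[C@@H]1C(=O)C[C@@H](O[Si](C)(C)C(C)(C)C)[C@H](C)[C@@](O)(C#C[C@@H](C)O[Si](C)(C)C(C)(C)C)[C@H]1O | intermediate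
18 | butenolide diol (C7=C11, O6–C12 lactone) | C1=C2C[C@@H](O[Si](C)(C)C(C)(C)C)[C@H](C)[C@@](O)(C#C[C@@H](C)O[Si](C)(C)C(C)(C)C)[C@@H](O)[C@@H]2OC1=O | intermediate
19 | cis-fused γ-lactone diol (6R,7S) | C1C(=O)O[C@@H]2[C@H]1C[C@@H](O[Si](C)(C)C(C)(C)C)[C@H](C)[C@@](O)(C#C[C@@H](C)O[Si](C)(C)C(C)(C)C)[C@H]2O | intermediate
20 | C11 dimethylaminomethyl lactone (C11 unassigned) | CN(C)CC1C(=O)O[C@@H]2[C@H]1C[C@@H](O[Si](C)(C)C(C)(C)C)[C@H](C)[C@@](O)(C#C[C@@H](C)O[Si](C)(C)C(C)(C)C)[C@H]2O | intermediate
21 | C11 trimethylammoniomethyl lactone iodide | C[N+](C)(C)CC1C(=O)O[C@@H]2[C@H]1C[C@@H](O[Si](C)(C)C(C)(C)C)[C@H](C)[C@@](O)(C#C[C@@H](C)O[Si](C)(C)C(C)(C)C)[C@H]2O.[I-] | intermediate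
22 | α-methylene-γ-lactone diol (C1–OH, C5–OH free) | C=C1C(=O)O[C@@H]2[C@H]1C[C@@H](O[Si](C)(C)C(C)(C)C)[C@H](C)[C@@](O)(C#C[C@@H](C)O[Si](C)(C)C(C)(C)C)[C@H]2O | intermediate
23 | (S)-2-methylbutanoic anhydride | CC[C@H](C)C(=O)OC(=O)[C@@H](C)CC | starting material
24 | C5 (S)-2-methylbutanoate of 22 | C=C1C(=O)O[C@@H]2[C@H]1C[C@@H](O[Si](C)(C)C(C)(C)C)[C@H](C)[C@@](O)(C#C[C@@H](C)O[Si](C)(C)C(C)(C)C)[C@H]2OC(=O)[C@@H](C)CC | intermediate
25 | alkynetriol (desilylated 24) | C=C1C(=O)O[C@@H]2[C@H]1C[C@@H](O)[C@H](C)[C@@](O)(C#C[C@@H](C)O)[C@H]2OC(=O)[C@@H](C)CC | intermediate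
26 | bridged (Z)-2-alkylidene oxolane (O9 bound to C2, C2=C3) | C=C1C(=O)O[C@@H]2[C@H]1C[C@@H]3[C@H](C)[C@@](O)(/C(O3)=C/[C@@H](C)O)[C@H]2OC(=O)[C@@H](C)CC | intermediate
27 | CNP0291806.4 | C=C1C(=O)O[C@@H]2[C@H]1C[C@@H](O)[C@H](C)[C@@](O)(C(=O)C[C@@H](C)O)[C@H]2OC(=O)[C@@H](C)CC | target

Total step count: 15. Longest linear sequence: 13 steps (5 to 27, steps 3–15).

Steps most likely to fail

Step 7. The 1,2-disubstituted enol ether may add too slowly to the doubly substituted ylide. Ylide dimerisation or cyclopropanation of 4 could then take over. The addition may also become stepwise, with loss of the E geometry and poor endo/exo or facial selectivity. The fallback builds ring A by two separate polar bond formations and sets out from 9. (E)-Crotylboronic acid pinacol ester is added to the activated C1 ketone through a closed Zimmerman–Traxler transition state (anti relation of C10–CH3 and C1–OH, alkynyl group axial) to give homoallylic tertiary alcohol F1. Ozonolysis of the terminal alkene (O3, then Me2S; the alkyne reacts more slowly) gives aldehyde F2. Soft enolisation (MgBr2·OEt2, i-Pr2NEt) closes the ring by intramolecular aldol addition of C8 to C9, giving aldol F3. Silylation of the secondary C9–OH (TBSCl, imidazole) comes back to the route at 13.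

Step 11. Hydride may attack the lactone carbonyl (1,2-addition) or fail to reach the fully substituted β-carbon C7. The fallback makes the acceptor doubly activated and avoids strong base, and it sets out from 15. Heating with Meldrum's acid acylates C6–OH to give malonic half ester F4. Piperidinium acetate induces an intramolecular Knoevenagel condensation with the C7 ketone to give α-carboxy butenolide F5. NaBH4 in THF–MeOH at 0 °C reduces the alkylidene malonate unit from the convex face to give α-carboxy lactone F6. Decarboxylative Mannich methylenation (aq CH2O, Et2NH, then NaOAc–AcOH) comes back to the route at 22.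

Step 15. The allylic C4 hydroxyl of the enol ether may ionise, giving a net Meyer–Schuster-type dehydration to the enone, or oxygen may be delivered to C3. The fallback hydrates before desilylation, so that no free propargylic or allylic secondary hydroxyl is present, and it uses a different directing group. It sets out from 24. Ph3PAuNTf2 in wet dioxane lets the C5 ester carbonyl attack C2 in a 6-exo-dig mode, and hydrolysis of the dioxenium intermediate gives bis-silyl ketone F7. HF·pyridine then comes back to the route at 27.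

Further compounds
F1 | step 7 | homoallylic tertiary alcohol from crotylation of 9 at C1 | CC1(C)O[C@H](C(=O)CC(=O)OC(C)(C)C)[C@H](O1)[C@](O)(C#C[C@@H](C)O[Si](C)(C)C(C)(C)C)[C@@H](C)C=C
F2 | step 7 | C9 aldehyde | CC1(C)O[C@H](C(=O)CC(=O)OC(C)(C)C)[C@H](O1)[C@](O)(C#C[C@@H](C)O[Si](C)(C)C(C)(C)C)[C@@H](C)C=O
F3 | step 7 | cycloheptanone aldol with free C9–OH | CC3(C)O[C@@H]2C(=O)C(C(=O)OC(C)(C)C)[C@@H](O)[C@H](C)[C@@](O)(C#C[C@@H](C)O[Si](C)(C)C(C)(C)C)[C@H]2O3
F4 | step 11 | C6–O malonic half ester of 15 | OC(=O)CC(=O)O[C@@H]1C(=O)C[C@@H](O[Si](C)(C)C(C)(C)C)[C@H](C)[C@@](O)(C#C[C@@H](C)O[Si](C)(C)C(C)(C)C)[C@H]1O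
F5 | step 11 | C11-carboxy butenolide | OC(=O)C1=C2C[C@@H](O[Si](C)(C)C(C)(C)C)[C@H](C)[C@@](O)(C#C[C@@H](C)O[Si](C)(C)C(C)(C)C)[C@@H](O)[C@@H]2OC1=O
F6 | step 11 | C11-carboxy cis-fused γ-lactone | OC(=O)C1C(=O)O[C@@H]2[C@H]1C[C@@H](O[Si](C)(C)C(C)(C)C)[C@H](C)[C@@](O)(C#C[C@@H](C)O[Si](C)(C)C(C)(C)C)[C@H]2O
F7 | step 15 | bis-TBS ether of the target | C=C1C(=O)O[C@@H]2[C@H]1C[C@@H](O[Si](C)(C)C(C)(C)C)[C@H](C)[C@@](O)(C(=O)C[C@@H](C)O[Si](C)(C)C(C)(C)C)[C@H]2OC(=O)[C@@H](C)CC
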